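**Retrosynthetic overview**
1. Target 19 ⇒ diol 17 + angelic anhydride 18: both angelates go on last by alkoxide acylation.
2. 17 ⇒ iodo-aldehyde 15: the ten-membered ring is closed last at C5–C6 (Nozaki–Hiyama–Kishi), which also sets C6.
3. 15 ⇒ enal 12 + pyruvic acid 13: the γ-lactone is made first by an amine-catalysed oxa-Michael/aldol annulation that sets C8, C7 and C11 (new method).
4. 12 ⇒ bromide 8 + propargyl alcohol 9 (copper acetylide coupling, then Ru redox isomerisation); 8 ⇒ 5-chloropent-1-yne 1 + silyloxyacetone 3 (Z-selective Wittig for C1=C10, Zr-catalysed carboalumination–iodination for C4=C5).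

Assumption: atoms are called C1–C15 by germacrane numbering (C6 and C11 carry the esters, C12 is the lactone carbonyl on O–C8), and 1, 3, 9, 13 and 18 are bought.

**Step 1**
Reactants: 1 5-chloropent-1-yne
Product: 2 triphenyl(pent-4-yn-1-yl)phosphonium iodide
Conditions: PPh3 (1.1 equiv), NaI (1.2 equiv), MeCN, reflux
Reagents that add atoms: triphenylphosphine, c1ccc(cc1)P(c1ccccc1)c1ccccc1; sodium iodide, [Na+].[I-]
Why: Finkelstein exchange to the primary iodide followed by SN2 quaternisation of the phosphine gives the Wittig salt, and the terminal alkyne is inert.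

**Step 2**
Reactants: 2 triphenyl(pent-4-yn-1-yl)phosphonium iodide; 3 1-[tert-butyl(dimethyl)silyloxy]propan-2-one
Product: 5 tert-butyl(dimethyl){[(2Z)-2-methylhept-2-en-6-yn-1-yl]oxy}silane, via phosphonium ylide 4 (not isolated)
Conditions: KN(SiMe3)2 (1.0 equiv), THF, −78 °C; then 3, −78 °C to rt
Reagents that add atoms: none
Why: Wittig olefination of an α-silyloxy ketone with a salt-free non-stabilised ylide is kinetically Z-selective (chain cis to the CH2O group), which fixes the C1=C10 geometry, and the ylide is not basic enough to deprotonate the alkyne C–H.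

**Step 3**
Reactants: 5 tert-butyl(dimethyl){[(2Z)-2-methylhept-2-en-6-yn-1-yl]oxy}silane
Product: 7 tert-butyl{[(2Z,6E)-7-iodo-2,6-dimethylhepta-2,6-dien-1-yl]oxy}dimethylsilane, via alkenylalane 6 (not isolated)
Conditions: AlMe3 (2.5 equiv), Cp2ZrCl2 (0.25 equiv), CH2Cl2, 0 °C to rt; then I2, THF, −30 °C
Reagents that add atoms: trimethylaluminium, C[Al](C)C; iodine, [I][I]
Why: Negishi zirconium-catalysed carboalumination adds Me–Al syn across the terminal alkyne (methyl to the internal carbon) and iodinolysis with retention gives the (E)-iodoalkene (C4=C5), while the trisubstituted alkene and the silyl ether are inert.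

**Step 4**
Reactants: 7 tert-butyl{[(2Z,6E)-7-iodo-2,6-dimethylhepta-2,6-dien-1-yl]oxy}dimethylsilane
Product: 8 (1E,5Z)-7-bromo-1-iodo-2,6-dimethylhepta-1,5-diene
Conditions: Ph3PBr2 (1.2 equiv), CH2Cl2, 0 °C
Reagents that add atoms: dibromo(triphenyl)phosphorane, BrP(Br)(c1ccccc1)(c1ccccc1)c1ccccc1
Why: Direct silyl ether to bromide conversion (oxyphosphonium formation, then SN2 by bromide at the primary carbon) avoids a separate deprotection and, at 0 °C, leaves the Z geometry and the allylic position unchanged.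

**Step 5**
Reactants: 8 (1E,5Z)-7-bromo-1-iodo-2,6-dimethylhepta-1,5-diene; 9 prop-2-yn-1-ol
Product: 11 (5Z,9E)-10-iodo-5,9-dimethyldeca-5,9-dien-2-yn-1-ol, via copper acetylide 10 (not isolated)
Conditions: 9 (2 equiv), CuI (1.0 equiv), K2CO3 (1.5 equiv), DMF, rt
Reagents that add atoms: none
Why: Copper-mediated alkyne–allyl halide coupling, in which the copper acetylide substitutes the primary allylic bromide at the unhindered CH2 to give the skipped enyne (C8–C9 bond), and the alkenyl iodide does not couple with copper acetylides at room temperature without palladium.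

**Step 6**
Reactants: 11 (5Z,9E)-10-iodo-5,9-dimethyldeca-5,9-dien-2-yn-1-ol
Product: 12 (2E,5Z,9E)-10-iodo-5,9-dimethyldeca-2,5,9-trienal
Conditions: (indenyl)RuCl(PPh3)2 (5 mol %), In(OTf)3 (5 mol %), camphorsulfonic acid (5 mol %), THF, 65 °C
Reagents that add atoms: none
Why: Ruthenium-catalysed redox isomerisation of a primary propargylic alcohol (internal 1,2-hydride shift, then protonation) gives the (E)-enal in one atom-economic step under near-neutral conditions that should leave isolated alkenes and the C–I bond alone.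

**Step 7**
Reactants: 12 (2E,5Z,9E)-10-iodo-5,9-dimethyldeca-2,5,9-trienal; 13 2-oxopropanoic acid (pyruvic acid)
Product: 15 (2R,3R,4R)-4-hydroxy-2-[(2Z,6E)-7-iodo-2,6-dimethylhepta-2,6-dien-1-yl]-4-methyl-5-oxooxolane-3-carbaldehyde, via oxa-Michael adduct 14 (not isolated)
Conditions: 13 (1.5 equiv), (S)-2-{bis[3,5-bis(trifluoromethyl)phenyl](trimethylsilyloxy)methyl}pyrrolidine (20 mol %), toluene, 0 °C to rt
Reagents that add atoms: none
Why: Proposed new method: the amine condenses with 12 to an E-iminium ion whose own pyruvate counter-ion adds through oxygen to C8 on the face away from the diaryl(silyloxy)methyl group (sets 8R), the β-acyloxy enamine 14 is then trapped before it can eliminate by a 5-enolexo aldol of C7 onto the activated α-keto ester carbonyl from the same open face (H8 eclipsing the enamine to avoid allylic strain puts the formyl group trans to the C8 chain, and the carbonyl oxygen turned toward the forming iminium puts the C11–OH cis to the formyl group, which is also the thermodynamic arrangement reachable by retro-aldol/aldol and C7 epimerisation), and hydrolysis releases 15 and the catalyst; the closest known reaction types are the iminium–enamine sulfa-Michael/aldol annulation of enals with mercaptoacetaldehyde and the oxa-Michael/aldol condensation of enals with salicylaldehydes.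

**Step 8**
Reactants: 15 (2R,3R,4R)-4-hydroxy-2-[(2Z,6E)-7-iodo-2,6-dimethylhepta-2,6-dien-1-yl]-4-methyl-5-oxooxolane-3-carbaldehyde
Product: 17 (6S,7R,8R,11R)-(1(10)Z,4E)-6,11-dihydroxygermacra-1(10),4-dien-12,8-olide, via alkenylchromium 16 (not isolated)
Conditions: CrCl2 (8 equiv), NiCl2 (2 mol %), DMSO/THF 3:1, 0.003 M by slow addition, rt
Reagents that add atoms: none
Why: Nozaki–Hiyama–Kishi reaction, in which nickel-catalysed C–I activation and transmetalation give alkenylchromium 16 with the E geometry kept, and this adds only to the aldehyde at high dilution to close the ten-membered ring; chelation of the trivalent chromium between the aldehyde oxygen and the cis C11–OH turns the carbonyl toward C11 so that C5 enters from the H7 side, which gives the 6S carbinol.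

**Step 9**
Reactants: 17 (6S,7R,8R,11R)-(1(10)Z,4E)-6,11-dihydroxygermacra-1(10),4-dien-12,8-olide; 18 (2Z)-2-methylbut-2-enoic anhydride (angelic anhydride)
Product: 19 (6S,7S,8R,11R)-(1(10)Z,4E)-6,11-bis[(2Z)-2-methylbut-2-enoyloxy]germacra-1(10),4-dien-12,8-olide (CNP0391997.3)
Conditions: 18 (3 equiv), THF, −78 °C; LiN(SiMe3)2 (2.4 equiv) added dropwise, −78 to −20 °C; aq. NH4Cl
Reagents that add atoms: none
Why: Alkoxide acylation with angelic anhydride keeps the Z geometry of the angelate because no nucleophilic amine catalyst is present, the base is added last so that each alkoxide is acylated as it forms before the C6 alkoxide can attack the lactone carbonyl, and no stereocentre is touched.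

**Compound list**
1 | 5-chloropent-1-yne | ClCCCC#C | starting material
2 | triphenyl(pent-4-yn-1-yl)phosphonium iodide | C#CCCC[P+](c1ccccc1)(c1ccccc1)c1ccccc1.[I-] | intermediate
3 | 1-[tert-butyl(dimethyl)silyloxy]propan-2-one | CC(=O)CO[Si](C)(C)C(C)(C)C | starting material
4 | triphenyl(pent-4-yn-1-ylidene)-λ5-phosphane (ylide of 2) | C#CCCC=P(c1ccccc1)(c1ccccc1)c1ccccc1 | intermediate
5 | tert-butyl(dimethyl){[(2Z)-2-methylhept-2-en-6-yn-1-yl]oxy}silane | CC(C)(C)[Si](C)(C)OC/C(C)=C\CCC#C | intermediate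
6 | dimethyl[(1E,5Z)-7-{[tert-butyl(dimethyl)silyl]oxy}-2,6-dimethylhepta-1,5-dien-1-yl]alumane | CC(C)(C)[Si](C)(C)OC/C(C)=C\CC/C(C)=C/[Al](C)C | intermediate
7 | tert-butyl{[(2Z,6E)-7-iodo-2,6-dimethylhepta-2,6-dien-1-yl]oxy}dimethylsilane | CC(C)(C)[Si](C)(C)OC/C(C)=C\CC/C(C)=C/I | intermediate
8 | (1E,5Z)-7-bromo-1-iodo-2,6-dimethylhepta-1,5-diene | BrC/C(C)=C\CC/C(C)=C/I | intermediate
9 | prop-2-yn-1-ol | C#CCO | starting material
10 | (3-hydroxyprop-1-yn-1-yl)copper (copper acetylide of 9) | OCC#C[Cu] | intermediate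
11 | (5Z,9E)-10-iodo-5,9-dimethyldeca-5,9-dien-2-yn-1-ol | OCC#CC/C(C)=C\CC/C(C)=C/I | intermediate
12 | (2E,5Z,9E)-10-iodo-5,9-dimethyldeca-2,5,9-trienal | O=C/C=C/C/C(C)=C\CC/C(C)=C/I | intermediate
13 | 2-oxopropanoic acid (pyruvic acid) | CC(=O)C(=O)O | starting material
14 | (3R,5Z,9E)-10-iodo-5,9-dimethyl-1-oxodeca-5,9-dien-3-yl 2-oxopropanoate (held on the catalyst as its enamine in step 7) | O=CC[C@H](OC(=O)C(C)=O)C/C(C)=C\CC/C(C)=C/I | intermediate
15 | (2R,3R,4R)-4-hydroxy-2-[(2Z,6E)-7-iodo-2,6-dimethylhepta-2,6-dien-1-yl]-4-methyl-5-oxooxolane-3-carbaldehyde (ring O1–C2 = C8, C3 = C7 with CHO = C6, C4 = C11, C5 = C12) | O=C[C@H]1[C@@](C)(O)C(=O)O[C@@H]1C/C(C)=C\CC/C(C)=C/I | intermediate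
16 | alkenylchromium dichloride of 15 (C–I replaced by C–CrCl2, trivalent chromium) | O=C[C@H]1[C@@](C)(O)C(=O)O[C@@H]1C/C(C)=C\CC/C(C)=C/[Cr](Cl)Cl | intermediate
17 | (6S,7R,8R,11R)-(1(10)Z,4E)-6,11-dihydroxygermacra-1(10),4-dien-12,8-olide | O[C@H]1/C=C(\C)CC/C=C(/C)C[C@H]2OC(=O)[C@](C)(O)[C@H]12 | intermediate
18 | (2Z)-2-methylbut-2-enoic anhydride (angelic anhydride) | C/C=C(/C)C(=O)OC(=O)/C(C)=C\C | starting material
19 | (6S,7S,8R,11R)-(1(10)Z,4E)-6,11-bis[(2Z)-2-methylbut-2-enoyloxy]germacra-1(10),4-dien-12,8-olide | C/C=C(/C)C(=O)O[C@H]1/C=C(\C)CC/C=C(/C)C[C@H]2OC(=O)[C@](C)(OC(=O)/C(C)=C\C)[C@H]12 | target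

**Totals**
Total steps: 9. Longest linear sequence: 9.

**Three steps most likely to fail**

Step 7 (new annulation). The carboxylate oxa-Michael addition is reversible and the skipped dienal can form a dienamine. The fallback uses known chemistry, sets out from 12 and comes back at 15. Amine-catalysed nucleophilic epoxidation of 12 (35% H2O2, the same (S)-diarylprolinol silyl ether, CH2Cl2) with NaBH4 quench gives [(2R,3R)-3-[(2Z,6E)-7-iodo-2,6-dimethylhepta-2,6-dien-1-yl]oxiran-2-yl]methanol F1, with the C8–O bond set by the catalyst in the same facial sense. Hydride opening at C7 with NaAlH2(OCH2CH2OMe)2 in THF at −20 °C gives (3R,5Z,9E)-10-iodo-5,9-dimethyldeca-5,9-diene-1,3-diol F2. TEMPO/PhI(OAc)2 oxidises only the primary alcohol to (3R,5Z,9E)-3-hydroxy-10-iodo-5,9-dimethyldeca-5,9-dienal F3. Pyruvoyl chloride/pyridine at −40 °C esterifies the secondary hydroxyl to give 14 as an isolated compound. Pyrrolidine/AcOH (20 mol %) in CHCl3 then closes 14 by an amine-catalysed 5-enolexo aldol, under substrate control from C8, to 15.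

Step 8 (ring closure and C6 configuration). Felkin-type addition would give the C6 epimer instead of the chelation product. The fallback sets out from 15 and comes back at 17. If the closure gives mainly (6R,7R,8R,11R)-(1(10)Z,4E)-6,11-dihydroxygermacra-1(10),4-dien-12,8-olide F4, the allylic carbinol of the crude diol mixture is oxidised with MnO2 to (7R,8R,11R)-(1(10)Z,4E)-11-hydroxy-6-oxogermacra-1(10),4-dien-12,8-olide F5. C6 is then set by reagent control with (S)-2-methyl-CBS-oxazaborolidine/BH3·SMe2, taking the alkenyl arm as the large group (the (R)-catalyst if the sense proves reversed), to give 17.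

Step 9 (double angeloylation). The tertiary C11–OH is hindered, and a free C6 alkoxide can translactonise. The fallback sets out from 17 and comes back at 19. Both hydroxyls are acylated without alkoxides using 2-[bis(2,2,2-trifluoroethoxy)phosphoryl]propanoyl chloride (pyridine, DMAP, CH2Cl2) to give (6S,7S,8R,11R)-(1(10)Z,4E)-6,11-bis{2-[bis(2,2,2-trifluoroethoxy)phosphoryl]propanoyloxy}germacra-1(10),4-dien-12,8-olide F6. Both angelates are then built on the molecule by twofold Still–Gennari olefination with acetaldehyde (KN(SiMe3)2, 18-crown-6, THF, −78 °C), which gives the Z esters of 19.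

**Further compounds**
F1 | step 7 | [(2R,3R)-3-[(2Z,6E)-7-iodo-2,6-dimethylhepta-2,6-dien-1-yl]oxiran-2-yl]methanol | OC[C@H]1O[C@@H]1C/C(C)=C\CC/C(C)=C/I
F2 | step 7 | (3R,5Z,9E)-10-iodo-5,9-dimethyldeca-5,9-diene-1,3-diol | OCC[C@H](O)C/C(C)=C\CC/C(C)=C/I
F3 | step 7 | (3R,5Z,9E)-3-hydroxy-10-iodo-5,9-dimethyldeca-5,9-dienal | O=CC[C@H](O)C/C(C)=C\CC/C(C)=C/I
F4 | step 8 | (6R,7R,8R,11R)-(1(10)Z,4E)-6,11-dihydroxygermacra-1(10),4-dien-12,8-olide | O[C@@H]1/C=C(\C)CC/C=C(/C)C[C@H]2OC(=O)[C@](C)(O)[C@H]12
F5 | step 8 | (7R,8R,11R)-(1(10)Z,4E)-11-hydroxy-6-oxogermacra-1(10),4-dien-12,8-olide | O=C1/C=C(\C)CC/C=C(/C)C[C@H]2OC(=O)[C@](C)(O)[C@H]12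
F6 | step 9 | (6S,7S,8R,11R)-(1(10)Z,4E)-6,11-bis{2-[bis(2,2,2-trifluoroethoxy)phosphoryl]propanoyloxy}germacra-1(10),4-dien-12,8-olide | CC(C(=O)O[C@H]1/C=C(\C)CC/C=C(/C)C[C@H]2OC(=O)[C@](C)(OC(=O)C(C)P(=O)(OCC(F)(F)F)OCC(F)(F)F)[C@H]12)P(=O)(OCC(F)(F)F)OCC(F)(F)F
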